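**Strategy.** The cyclobutane ring is made by contracting a pyrrolidine. A nitrogen atom is inserted, in thought, between cyclobutane C2 (benzylic, bearing the 4-hydroxyphenyl ring) and C3 (α to the esterified carboxyl); the resulting all-trans 3,5-diarylpyrrolidine-2,4-dicarboxylate is the adduct of a glycine-derived azomethine ylide and a caffeate, so one catalytic asymmetric [3+2] cycloaddition sets the absolute configuration. In the key step an iodonitrene turns the amine into a 1,1-diazene; loss of N2 leaves a 1,4-biradical, stabilised by exactly that aryl ring and that ester carbonyl, which collapses to the C2–C3 bond with retention. Ester differentiation, coupling with protected danshensu and one hydrogenolysis finish the route.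

Key step: step 4

Assumption: (R)-DTBM-Segphos is taken as the ligand antipode that delivers the (2R,3R,4S,5S) exo adduct 6; if the sense of induction is the opposite, the (S)-ligand is used and nothing else changes.

Step 1
Reactants: 1 caffeic acid
Product: 2 benzyl (E)-3-[3,4-bis(benzyloxy)phenyl]prop-2-enoate
Conditions: BnBr (3.5 equiv), K2CO3 (4 equiv), DMF, 60 °C
Reagents that add atoms: benzyl bromide, BrCc1ccccc1
Why: Williamson O-alkylation of both phenoxides and SN2 alkylation of the carboxylate under carbonate should give the tribenzyl compound; the E alkene is untouched and no stereocenter is formed.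

Step 2
Reactants: 3 glycine tert-butyl ester, 4 4-(benzyloxy)benzaldehyde, 2 benzyl (E)-3-[3,4-bis(benzyloxy)phenyl]prop-2-enoate
Product: 6 4-benzyl 2-tert-butyl (2R,3R,4S,5S)-5-[4-(benzyloxy)phenyl]-3-[3,4-bis(benzyloxy)phenyl]pyrrolidine-2,4-dicarboxylate (exo adduct), via imine 5 (not isolated)
Conditions: 3 + 4, 4 Å MS, THF, rt; then Cu(CH3CN)4PF6 (5 mol %), (R)-DTBM-Segphos (5.5 mol %), Cs2CO3 (20 mol %), 2, rt to 40 °C
Reagents that add atoms: none
Why: Condensation gives imine 5, whose N,O-chelated W-shaped ylide on monovalent copper should add to the E-cinnamate in a catalytic asymmetric exo-selective 1,3-dipolar cycloaddition (Michael–Mannich sense, ylide α-carbon to the aryl-bearing β-carbon): the W geometry makes C2-ester and C5-aryl cis, the E alkene makes C3-aryl and C4-ester trans, the exo approach enforced by the bulky bisphosphine puts the C4 ester trans to the C5 aryl (so the two aryl groups are cis), and the ligand selects the face and hence the absolute configuration at C3 and C5.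

Step 3
Reactants: 6 exo adduct
Product: 7 4-benzyl 2-tert-butyl (2S,3R,4S,5S)-5-[4-(benzyloxy)phenyl]-3-[3,4-bis(benzyloxy)phenyl]pyrrolidine-2,4-dicarboxylate (all-trans)
Conditions: NaOBn (0.3 equiv), BnOH (3 equiv), THF, 40 °C; then AcOH
Reagents that add atoms: none
Why: Base-mediated epimerisation of an ester α-stereocenter: reversible deprotonation at C2 should move the crowded 2,3-cis/2,5-cis isomer to the thermodynamically preferred all-trans pyrrolidine, while C3 and C5 are not acidic, C4 is already trans to both neighbours, benzyloxide exchange at the benzyl ester is degenerate and the tert-butyl ester resists transesterification.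

Step 4
Reactants: 7 all-trans pyrrolidine
Product: 10 1-benzyl 3-tert-butyl (1R,2R,3S,4S)-2-[4-(benzyloxy)phenyl]-4-[3,4-bis(benzyloxy)phenyl]cyclobutane-1,3-dicarboxylate (all-trans), via 1,1-diazene 8 (not isolated), via 1,4-biradical 9 (not isolated)
Conditions: PhI(OH)OTs (2.5 equiv), ammonium carbamate (8 equiv), CF3CH2OH, 80 °C
Reagents that add atoms: none
Why: PhI(OH)OTs and ammonia (from ammonium carbamate) form an iodonitrene that transfers NH to the pyrrolidine nitrogen, loss of iodobenzene gives the 1,1-diazene 8, and extrusion of N2 leaves the singlet 1,4-biradical 9 whose benzylic centre (bearing the 4-benzyloxyphenyl ring) and α-ester centre recombine to the new C–C bond. The closest known reaction type is the iodonitrene-mediated nitrogen deletion (ring contraction) of pyrrolidines to cyclobutanes, shown on polysubstituted pyrrolidine-2-carboxylates from azomethine ylide cycloadditions and related to the oxidation of N-aminopyrrolidines. The four-membered ring is closed by intramolecular radical–radical coupling between C2 and C5 of the former five-membered ring, not by a polar closure. Both carbons of the new bond are stereocenters already present in 7 and should be carried over with retention, because collapse of the singlet biradical is faster than rotation about its C–C bonds and the all-trans arrangement is also the least strained; C3 and C4 are not touched. The step needs ring closure to beat β-scission of the biradical into two alkenes, and nitrogen transfer to beat oxidation of the electron-rich arenes by the trivalent iodine reagent; the all-trans substitution (no eclipsing groups in the closing geometry), the benzyl-protected phenols and the large excess of ammonia source are meant to secure this.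

Step 5
Reactants: 10 cyclobutane diester
Product: 11 (1S,2S,3R,4R)-3-[(benzyloxy)carbonyl]-2-[4-(benzyloxy)phenyl]-4-[3,4-bis(benzyloxy)phenyl]cyclobutane-1-carboxylic acid (all-trans)
Conditions: TFA/CH2Cl2 (1:4), 0 °C to rt
Reagents that add atoms: none
Why: Acidolysis of the tert-butyl ester (loss of the tert-butyl cation as isobutene) should free only this carboxylic acid, since benzyl esters and aryl benzyl ethers tolerate brief TFA treatment, and no stereocenter is touched (the descriptors change only because numbering and priorities change).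

Step 6
Reactants: 12 (R)-3-(3,4-dihydroxyphenyl)lactic acid (danshensu)
Product: 13 benzyl (2R)-3-[3,4-bis(benzyloxy)phenyl]-2-hydroxypropanoate
Conditions: BnBr (3.3 equiv), K2CO3 (3.5 equiv), DMF, rt, under N2
Reagents that add atoms: benzyl bromide, BrCc1ccccc1
Why: Carbonate deprotonates only the phenols and the carboxylic acid, so Williamson etherification and carboxylate alkylation should leave the secondary alcohol free and the (R) center, which carbonate does not deprotonate, intact.

Step 7
Reactants: 11 cyclobutane monoacid, 13 benzyl (2R)-3-[3,4-bis(benzyloxy)phenyl]-2-hydroxypropanoate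
Product: 14 1-benzyl 3-{(2R)-1-(benzyloxy)-3-[3,4-bis(benzyloxy)phenyl]-1-oxopropan-2-yl} (1R,2R,3S,4S)-2-[4-(benzyloxy)phenyl]-4-[3,4-bis(benzyloxy)phenyl]cyclobutane-1,3-dicarboxylate
Conditions: DCC (1.3 equiv), DMAP (0.3 equiv), CH2Cl2, 0 °C to rt
Reagents that add atoms: none
Why: Steglich esterification: the acylpyridinium of the hindered acid should acylate the secondary alcohol without breaking its C–O bond (configuration retained), and any transient enolisation at the cyclobutane α-carbon returns to the favoured all-trans isomer.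

Step 8
Reactants: 14 heptabenzyl precursor
Product: 15 (1R,2R,3S,4S)-3-{[(1R)-1-carboxy-2-(3,4-dihydroxyphenyl)ethoxy]carbonyl}-4-(3,4-dihydroxyphenyl)-2-(4-hydroxyphenyl)cyclobutane-1-carboxylic acid (target)
Conditions: H2 (1 atm), Pd/C (10 wt % Pd), THF/MeOH, rt
Reagents that add atoms: none
Why: Catalytic hydrogenolysis should cleave all seven benzylic C–O bonds (five aryl benzyl ethers, two benzyl esters), while the lactate ester C–O bond is not benzylic and the cyclobutane has no bond between two benzylic carbons, so ring and stereocenters are untouched.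

**Compound list**

1 | caffeic acid, (E)-3-(3,4-dihydroxyphenyl)prop-2-enoic acid | O=C(O)/C=C/c1ccc(O)c(O)c1 | starting material
2 | benzyl (E)-3-[3,4-bis(benzyloxy)phenyl]prop-2-enoate | O=C(OCc1ccccc1)/C=C/c1ccc(OCc2ccccc2)c(OCc2ccccc2)c1 | intermediate
3 | glycine tert-butyl ester (tert-butyl 2-aminoacetate, free base) | NCC(=O)OC(C)(C)C | starting material
4 | 4-(benzyloxy)benzaldehyde | O=Cc1ccc(OCc2ccccc2)cc1 | starting material
5 | tert-butyl (E)-2-{[4-(benzyloxy)benzylidene]amino}acetate (imine, not isolated) | CC(C)(C)OC(=O)C/N=C/c1ccc(OCc2ccccc2)cc1 | intermediate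
6 | 4-benzyl 2-tert-butyl (2R,3R,4S,5S)-5-[4-(benzyloxy)phenyl]-3-[3,4-bis(benzyloxy)phenyl]pyrrolidine-2,4-dicarboxylate (exo adduct: C2 ester, C3 aryl and C5 aryl on one face, C4 ester on the other) | O=C(OCc1ccccc1)[C@@H]1[C@@H](c2ccc(OCc3ccccc3)cc2)N[C@@H](C(=O)OC(C)(C)C)[C@H]1c1ccc(OCc2ccccc2)c(OCc2ccccc2)c1 | intermediate
7 | 4-benzyl 2-tert-butyl (2S,3R,4S,5S)-5-[4-(benzyloxy)phenyl]-3-[3,4-bis(benzyloxy)phenyl]pyrrolidine-2,4-dicarboxylate (all-trans) | O=C(OCc1ccccc1)[C@@H]1[C@@H](c2ccc(OCc3ccccc3)cc2)N[C@H](C(=O)OC(C)(C)C)[C@H]1c1ccc(OCc2ccccc2)c(OCc2ccccc2)c1 | intermediate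
8 | 1,1-diazene (isodiazene) on the ring nitrogen of 7, ring configuration unchanged (not isolated) | O=C(OCc1ccccc1)[C@@H]1[C@@H](c2ccc(OCc3ccccc3)cc2)[N+](=[N-])[C@H](C(=O)OC(C)(C)C)[C@H]1c1ccc(OCc2ccccc2)c(OCc2ccccc2)c1 | intermediate
9 | open-chain 1,4-biradical from 8 after loss of N2: radical centres at the former C5 (benzylic) and former C2 (α to CO2tBu), the two inner stereocenters unchanged (not isolated) | O=C(OCc1ccccc1)[C@H]([CH]c1ccc(OCc2ccccc2)cc1)[C@@H]([CH]C(=O)OC(C)(C)C)c1ccc(OCc2ccccc2)c(OCc2ccccc2)c1 | intermediate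
10 | 1-benzyl 3-tert-butyl (1R,2R,3S,4S)-2-[4-(benzyloxy)phenyl]-4-[3,4-bis(benzyloxy)phenyl]cyclobutane-1,3-dicarboxylate (all-trans) | O=C(OCc1ccccc1)[C@@H]1[C@@H](c2ccc(OCc3ccccc3)cc2)[C@H](C(=O)OC(C)(C)C)[C@H]1c1ccc(OCc2ccccc2)c(OCc2ccccc2)c1 | intermediate
11 | (1S,2S,3R,4R)-3-[(benzyloxy)carbonyl]-2-[4-(benzyloxy)phenyl]-4-[3,4-bis(benzyloxy)phenyl]cyclobutane-1-carboxylic acid (all-trans, same spatial arrangement as 10) | O=C(OCc1ccccc1)[C@@H]1[C@@H](c2ccc(OCc3ccccc3)cc2)[C@H](C(=O)O)[C@H]1c1ccc(OCc2ccccc2)c(OCc2ccccc2)c1 | intermediate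
12 | (2R)-3-(3,4-dihydroxyphenyl)-2-hydroxypropanoic acid (danshensu) | O[C@H](Cc1ccc(O)c(O)c1)C(=O)O | starting material
13 | benzyl (2R)-3-[3,4-bis(benzyloxy)phenyl]-2-hydroxypropanoate | O[C@H](Cc1ccc(OCc2ccccc2)c(OCc2ccccc2)c1)C(=O)OCc1ccccc1 | intermediate
14 | 1-benzyl 3-{(2R)-1-(benzyloxy)-3-[3,4-bis(benzyloxy)phenyl]-1-oxopropan-2-yl} (1R,2R,3S,4S)-2-[4-(benzyloxy)phenyl]-4-[3,4-bis(benzyloxy)phenyl]cyclobutane-1,3-dicarboxylate | O=C(OCc1ccccc1)[C@@H]1[C@@H](c2ccc(OCc3ccccc3)cc2)[C@H](C(=O)O[C@H](Cc2ccc(OCc3ccccc3)c(OCc3ccccc3)c2)C(=O)OCc2ccccc2)[C@H]1c1ccc(OCc2ccccc2)c(OCc2ccccc2)c1 | intermediate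
15 | (1R,2R,3S,4S)-3-{[(1R)-1-carboxy-2-(3,4-dihydroxyphenyl)ethoxy]carbonyl}-4-(3,4-dihydroxyphenyl)-2-(4-hydroxyphenyl)cyclobutane-1-carboxylic acid (CNP0270917.1) | O=C(O)[C@@H]1[C@@H](c2ccc(O)cc2)[C@H](C(=O)O[C@H](Cc2ccc(O)c(O)c2)C(=O)O)[C@H]1c1ccc(O)c(O)c1 | target

**Count.** Total: 8 steps. Longest linear sequence: 7 steps (1, 2, 3, 4, 5, 7, 8); step 6 is a one-step side branch.

**Steps most likely to fail**

Step 4 (key step). After loss of N2 the 1,4-biradical may fragment by β-scission into two alkenes instead of closing. The trivalent iodine reagent may also oxidise the benzyloxy-substituted arenes, or over-oxidise the amine before nitrogen transfer. Fallback: from 7, the N–N bond is made without an oxidant and the diazene is generated under neutral conditions. N-Nitrosation (tert-butyl nitrite, CH2Cl2, rt) gives the N-nitrosopyrrolidine F1. Reduction (Zn, AcOH/MeOH, 0 °C) gives the N-aminopyrrolidine F2. Oxidation of this 1,1-disubstituted hydrazine with HgO (CH2Cl2, 0 °C to rt) generates the same 1,1-diazene at low temperature and without acid or fluoro-alcohol, and the route is rejoined at 10.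

Step 2. The electron-rich β-aryl acrylate may react slowly, and the approach of the dipolarophile may not be cleanly exo or face-selective. The diastereomer with trans aryl groups cannot be corrected by any later step. Fallback: from 2, contra-thermodynamic E-to-Z photoisomerisation by energy transfer (fac-Ir(ppy)3, blue LEDs, MeCN) gives the (Z)-cinnamate F3. Its cycloaddition with imine 5 under endo-selective monovalent-silver catalysis (AgOAc, (S)-QUINAP, iPr2NEt, THF, −20 °C; ligand antipode chosen for the configuration drawn) gives the all-cis pyrrolidine F4, in which the two aryl groups are again cis. NaOBn/BnOH in THF then epimerises both ester-bearing carbons (C2 and C4), and the route is rejoined at 7.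

Step 3. Proton exchange at C2 of the secondary α-amino tert-butyl ester may be too slow, or ring opening by retro-aza-Michael reaction from the C4 enolate may consume material before equilibrium is reached. Fallback: from 6, the ring contraction is run first (PhI(OH)OTs, ammonium carbamate, CF3CH2OH, 80 °C) to give the cyclobutane F5, in which the tert-butyl ester is cis to both aryl groups. Base equilibration of this amine-free diester (NaOBn, BnOH/THF, 50 °C), a truxillate-type epimerisation with a large driving force, then gives 10.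

**Further compounds**

F1 | step 4 | 4-benzyl 2-tert-butyl (2S,3R,4S,5S)-5-[4-(benzyloxy)phenyl]-3-[3,4-bis(benzyloxy)phenyl]-1-nitrosopyrrolidine-2,4-dicarboxylate | O=C(OCc1ccccc1)[C@@H]1[C@@H](c2ccc(OCc3ccccc3)cc2)N(N=O)[C@H](C(=O)OC(C)(C)C)[C@H]1c1ccc(OCc2ccccc2)c(OCc2ccccc2)c1
F2 | step 4 | 4-benzyl 2-tert-butyl (2S,3R,4S,5S)-1-amino-5-[4-(benzyloxy)phenyl]-3-[3,4-bis(benzyloxy)phenyl]pyrrolidine-2,4-dicarboxylate | O=C(OCc1ccccc1)[C@@H]1[C@@H](c2ccc(OCc3ccccc3)cc2)N(N)[C@H](C(=O)OC(C)(C)C)[C@H]1c1ccc(OCc2ccccc2)c(OCc2ccccc2)c1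
F3 | step 2 | benzyl (Z)-3-[3,4-bis(benzyloxy)phenyl]prop-2-enoate | O=C(OCc1ccccc1)/C=C\c1ccc(OCc2ccccc2)c(OCc2ccccc2)c1
F4 | step 2 | 4-benzyl 2-tert-butyl (2R,3R,4R,5S)-5-[4-(benzyloxy)phenyl]-3-[3,4-bis(benzyloxy)phenyl]pyrrolidine-2,4-dicarboxylate (all-cis) | O=C(OCc1ccccc1)[C@H]1[C@@H](c2ccc(OCc3ccccc3)cc2)N[C@@H](C(=O)OC(C)(C)C)[C@H]1c1ccc(OCc2ccccc2)c(OCc2ccccc2)c1
F5 | step 3 | 1-benzyl 3-tert-butyl (1R,2R,3R,4S)-2-[4-(benzyloxy)phenyl]-4-[3,4-bis(benzyloxy)phenyl]cyclobutane-1,3-dicarboxylate (C3 epimer of 10) | O=C(OCc1ccccc1)[C@@H]1[C@@H](c2ccc(OCc3ccccc3)cc2)[C@@H](C(=O)OC(C)(C)C)[C@H]1c1ccc(OCc2ccccc2)c(OCc2ccccc2)c1
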